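**Plan**
- Retrosynthetic cuts, in order: the feruloyl ester C–O bond; the O–CH3 bond at C7; together, the O1–C7a and C7–O bonds of ring A; the C2–C3 bond (aldol); the C5–CH2 bond of the propyl chain (B-alkyl Suzuki–Miyaura).
- Forward: the silyloxypropyl chain is coupled to 5-bromo-2-fluorophenylacetic acid, the acid is loaded on the auxiliary, and the aldol joins rings A and B through the future C2–C3 bond. Auxiliary removal and primary silylation follow; the dihydrofuran ring (the only ring formed) then closes onto an aryne, which also oxygenates C7. Methylation, TBS removal, esterification and global desilylation finish the route.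
- Stereochemistry: both centres come from one Evans syn aldol with (R)-4-benzyloxazolidin-2-one, giving the (2R,3R) adduct. Neither centre is touched afterwards, so the syn pair becomes the (2R,3S) trans ring. The E alkene is bought with ferulic acid.
- Enabling feature: ring A carries two oxygens on neighbouring carbons, O1 on C7a and the methoxy oxygen on C7, and C7a is ortho to C3a, which holds the C3–C2–O tether. Both oxygens can therefore be delivered across a C7–C7a aryne made from a 2-fluoroarene that has no oxygen on ring A.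

Key step: step 7

Assumption: the descriptors of the target string are read as (2R,3S), the trans-2,3-disubstituted 2,3-dihydrobenzofuran; allyloxy(tert-butyl)dimethylsilane is taken as a purchasable reagent.

**Route**

Step 1
Reactants: 1 allyloxy(tert-butyl)dimethylsilane; 2 2-(5-bromo-2-fluorophenyl)acetic acid
Product: 4 2-[5-(3-tert-butyldimethylsilyloxypropyl)-2-fluorophenyl]acetic acid, via B-(3-tert-butyldimethylsilyloxypropyl)-9-borabicyclo[3.3.1]nonane 3 (not isolated)
Conditions: 1, 9-BBN-H, THF, 0 °C → rt; then 2 (pre-mixed with 3 M aq NaOH), PdCl2(dppf) (3 mol%; dppf = 1,1'-bis(diphenylphosphino)ferrocene), THF, 65 °C; citric acid work-up to pH 4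
Reagents that add atoms: none
Why: Anti-Markovnikov hydroboration gives a primary B-alkyl-9-BBN that undergoes B-alkyl Suzuki–Miyaura coupling with the aryl bromide under aqueous hydroxide, the acid travelling as its inert sodium carboxylate and the C–F bond and the alkyl TBS ether staying intact.

Step 2
Reactants: 4 2-[5-(3-tert-butyldimethylsilyloxypropyl)-2-fluorophenyl]acetic acid; 5 (R)-4-benzyloxazolidin-2-one
Product: 7 (R)-4-benzyl-3-{2-[5-(3-tert-butyldimethylsilyloxypropyl)-2-fluorophenyl]acetyl}oxazolidin-2-one, via mixed pivalic anhydride 6 (not isolated)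
Conditions: PivCl, Et3N, THF, −20 °C; then 5, LiCl, −20 °C → rt
Reagents that add atoms: none
Why: Mixed-anhydride N-acylation of the oxazolidinone under LiCl/Et3N activation is the standard way to load an arylacetic acid on the auxiliary and needs no strong base.

Step 3
Reactants: 8 vanillin
Product: 9 3-methoxy-4-(triisopropylsilyloxy)benzaldehyde
Conditions: TIPSCl, imidazole, DMF, rt
Reagents that add atoms: triisopropylsilyl chloride, CC(C)[Si](Cl)(C(C)C)C(C)C
Why: Imidazole-promoted silylation of a phenol is routine, and the bulky TIPS ether is chosen because it withstands alkyllithium and mild base and shields ring B in step 7.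

Step 4
Reactants: 7 (R)-4-benzyl-3-{2-[5-(3-tert-butyldimethylsilyloxypropyl)-2-fluorophenyl]acetyl}oxazolidin-2-one; 9 3-methoxy-4-(triisopropylsilyloxy)benzaldehyde
Product: 12 (R)-4-benzyl-3-[(2R,3R)-2-[5-(3-tert-butyldimethylsilyloxypropyl)-2-fluorophenyl]-3-hydroxy-3-(3-methoxy-4-triisopropylsilyloxyphenyl)propanoyl]oxazolidin-2-one, via Z dibutylboron enolate 10 (not isolated), via dibutylboron aldolate 11 (not isolated)
Conditions: Bu2BOTf, i-Pr2NEt, CH2Cl2, 0 °C; then 9, −78 → 0 °C; pH 7 phosphate buffer, MeOH, 30% aq H2O2, 0 °C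
Reagents that add atoms: none
Why: Evans syn aldol, in which the Z boron enolate reacts through a closed chair transition state on the enolate face turned away from the benzyl group of the (R)-auxiliary, so that both stereocentres are set together as (2R,3R) with syn relative configuration.

Step 5
Reactants: 12 (R)-4-benzyl-3-[(2R,3R)-2-[5-(3-tert-butyldimethylsilyloxypropyl)-2-fluorophenyl]-3-hydroxy-3-(3-methoxy-4-triisopropylsilyloxyphenyl)propanoyl]oxazolidin-2-one
Product: 13 (1R,2S)-2-[5-(3-tert-butyldimethylsilyloxypropyl)-2-fluorophenyl]-1-(3-methoxy-4-triisopropylsilyloxyphenyl)propane-1,3-diol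
Conditions: LiBH4, MeOH (1 equiv), THF, 0 °C
Reagents that add atoms: none
Why: Reductive cleavage of an N-acyl oxazolidinone with LiBH4 is standard for aldol adducts and runs at 0 °C where retro-aldol is slow; no bond at either stereocentre is broken, and the descriptor of the aryl-bearing carbon changes from R to S only because the CIP priorities change.

Step 6
Reactants: 13 (1R,2S)-2-[5-(3-tert-butyldimethylsilyloxypropyl)-2-fluorophenyl]-1-(3-methoxy-4-triisopropylsilyloxyphenyl)propane-1,3-diol
Product: 14 (1R,2S)-2-[5-(3-tert-butyldimethylsilyloxypropyl)-2-fluorophenyl]-1-(3-methoxy-4-triisopropylsilyloxyphenyl)-3-(triisopropylsilyloxy)propan-1-ol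
Conditions: TIPSCl (1.1 equiv), imidazole, CH2Cl2, 0 °C → rt
Reagents that add atoms: triisopropylsilyl chloride, CC(C)[Si](Cl)(C(C)C)C(C)C
Why: Sterically controlled monosilylation of a 1,3-diol, the bulky chlorosilane taking the primary hydroxyl and leaving the hindered secondary benzylic one free.

Step 7
Reactants: 14 (1R,2S)-2-[5-(3-tert-butyldimethylsilyloxypropyl)-2-fluorophenyl]-1-(3-methoxy-4-triisopropylsilyloxyphenyl)-3-(triisopropylsilyloxy)propan-1-ol
Product: 19 (2R,3S)-5-(3-tert-butyldimethylsilyloxypropyl)-2-(3-methoxy-4-triisopropylsilyloxyphenyl)-3-(triisopropylsilyloxymethyl)-2,3-dihydrobenzofuran-7-ol, via C-lithiated fluoroarene lithium alkoxide 15 (not isolated), via aryne lithium alkoxide 16 (not isolated), via 7-lithio-2,3-dihydrobenzofuran 17 (not isolated), via dimethyl 7-boronate 18 (not isolated)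
Conditions: s-BuLi (2.2 equiv), THF (dilute), −78 °C; warm to −30 °C; recool to −78 °C, B(OMe)3, → rt; then AcOH, 30% aq H2O2, 0 °C
Reagents that add atoms: hydrogen peroxide, OO
Why: The first equivalent of s-BuLi forms the lithium alkoxide and the second removes the only hydrogen ortho to fluorine (the future C7), after which warming expels LiF to give the C7–C7a aryne, the tethered alkoxide adds to C7a, and the resulting C7 aryllithium is borylated and oxidised with aryl migration from boron to oxygen. The closest known reaction type is aryne ring closure by a tethered heteroatom nucleophile with electrophilic quench of the ortho-alkoxy aryllithium, joined to the routine borylation–oxidation of an aryllithium. The dihydrofuran ring closes in a 5-exo-dig sense, the oxygen attacking the in-plane orbital at C7a within the plane of ring A while the aryne bond stays outside the new ring. No stereocentre is made or broken, so the (1R,2S) syn pair of 14 becomes the (2R,3S) trans ring by retention at both carbons. The step needs site-selective metalation and regioselective aryne capture: fluorine is the strongest acidifying group and its other ortho position (C3a) is substituted, the aryl TIPS ether shields ring B, the tether can reach C7a but not C7, and the primary oxygen, which would be equally placed for five-membered closure, is blocked by a TIPS group bulky enough not to migrate to the alkoxide. Only a slight excess of s-BuLi is used so that no alkyllithium remains to add to the aryne.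

Step 8
Reactants: 19 (2R,3S)-5-(3-tert-butyldimethylsilyloxypropyl)-2-(3-methoxy-4-triisopropylsilyloxyphenyl)-3-(triisopropylsilyloxymethyl)-2,3-dihydrobenzofuran-7-ol
Product: 20 (2R,3S)-5-(3-tert-butyldimethylsilyloxypropyl)-7-methoxy-2-(3-methoxy-4-triisopropylsilyloxyphenyl)-3-(triisopropylsilyloxymethyl)-2,3-dihydrobenzofuran
Conditions: MeI, K2CO3, acetone, rt
Reagents that add atoms: iodomethane, CI
Why: Williamson O-methylation of the only free phenol under weak, non-protic base, conditions under which the aryl and alkyl silyl ethers and both benzylic stereocentres should be stable.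

Step 9
Reactants: 20 (2R,3S)-5-(3-tert-butyldimethylsilyloxypropyl)-7-methoxy-2-(3-methoxy-4-triisopropylsilyloxyphenyl)-3-(triisopropylsilyloxymethyl)-2,3-dihydrobenzofuran
Product: 21 3-[(2R,3S)-7-methoxy-2-(3-methoxy-4-triisopropylsilyloxyphenyl)-3-(triisopropylsilyloxymethyl)-2,3-dihydrobenzofuran-5-yl]propan-1-ol
Conditions: PPTS (0.2 equiv), MeOH/CH2Cl2, rt
Reagents that add atoms: none
Why: Selective acid-catalysed methanolysis, the unhindered primary TBS ether being cleaved far faster than the bulkier primary TIPS ether on a branched carbon and the acid-resistant aryl TIPS ether.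

Step 10
Reactants: 22 ferulic acid
Product: 24 (E)-3-[4-(tert-butyldimethylsilyloxy)-3-methoxyphenyl]prop-2-enoic acid, via silyl ester silyl ether 23 (not isolated)
Conditions: TBSCl (2.5 equiv), imidazole, DMF, rt; then K2CO3, THF/H2O, 0 °C; mild acid work-up
Reagents that add atoms: tert-butyldimethylsilyl chloride, CC(C)(C)[Si](C)(C)Cl
Why: Exhaustive silylation followed by selective hydrolysis of the much more labile silyl ester is the usual way to mask the phenol of a hydroxycinnamic acid and leaves the E alkene untouched.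

Step 11
Reactants: 21 3-[(2R,3S)-7-methoxy-2-(3-methoxy-4-triisopropylsilyloxyphenyl)-3-(triisopropylsilyloxymethyl)-2,3-dihydrobenzofuran-5-yl]propan-1-ol; 24 (E)-3-[4-(tert-butyldimethylsilyloxy)-3-methoxyphenyl]prop-2-enoic acid
Product: 25 3-[(2R,3S)-7-methoxy-2-(3-methoxy-4-triisopropylsilyloxyphenyl)-3-(triisopropylsilyloxymethyl)-2,3-dihydrobenzofuran-5-yl]propyl (E)-3-[4-(tert-butyldimethylsilyloxy)-3-methoxyphenyl]prop-2-enoate
Conditions: EDC·HCl, DMAP, CH2Cl2, 0 °C → rt
Reagents that add atoms: none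
Why: Steglich esterification of an unhindered primary alcohol with a phenol-protected cinnamic acid proceeds under near-neutral conditions with retention of the E geometry.

Step 12
Reactants: 25 3-[(2R,3S)-7-methoxy-2-(3-methoxy-4-triisopropylsilyloxyphenyl)-3-(triisopropylsilyloxymethyl)-2,3-dihydrobenzofuran-5-yl]propyl (E)-3-[4-(tert-butyldimethylsilyloxy)-3-methoxyphenyl]prop-2-enoate
Product: 26 3-[(2R,3S)-2-(4-hydroxy-3-methoxyphenyl)-3-(hydroxymethyl)-7-methoxy-2,3-dihydrobenzofuran-5-yl]propyl (E)-3-(4-hydroxy-3-methoxyphenyl)prop-2-enoate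
Conditions: TBAF, AcOH (1:1, 4 equiv each), THF, 0 °C → rt
Reagents that add atoms: none
Why: Fluoride-mediated global desilylation buffered with acetic acid removes the two aryl silyl ethers and the primary TIPS ether near neutrality, so that the cinnamate ester survives and the 2-(4-hydroxyaryl)dihydrobenzofuran is not opened through a quinone methide.

**Compound list**

1 | allyloxy(tert-butyl)dimethylsilane | C=CCO[Si](C)(C)C(C)(C)C | starting material
2 | 2-(5-bromo-2-fluorophenyl)acetic acid | OC(=O)Cc1cc(Br)ccc1F | starting material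
3 | 9-[3-(tert-butyldimethylsilyloxy)propyl]-9-borabicyclo[3.3.1]nonane (formed in the flask) | CC(C)(C)[Si](C)(C)OCCCB1C2CCCC1CCC2 | intermediate
4 | 2-[5-(3-tert-butyldimethylsilyloxypropyl)-2-fluorophenyl]acetic acid | OC(=O)Cc1cc(CCCO[Si](C)(C)C(C)(C)C)ccc1F | intermediate
5 | (R)-4-benzyloxazolidin-2-one | O=C1N[C@H](Cc2ccccc2)CO1 | starting material
6 | mixed anhydride of 4 and pivalic acid (formed in the flask) | CC(C)(C)C(=O)OC(=O)Cc1cc(CCCO[Si](C)(C)C(C)(C)C)ccc1F | intermediate
7 | (R)-4-benzyl-3-{2-[5-(3-tert-butyldimethylsilyloxypropyl)-2-fluorophenyl]acetyl}oxazolidin-2-one | O=C(Cc1cc(CCCO[Si](C)(C)C(C)(C)C)ccc1F)N1[C@H](Cc2ccccc2)COC1=O | intermediate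
8 | vanillin (4-hydroxy-3-methoxybenzaldehyde) | COc1cc(C=O)ccc1O | starting material
9 | 3-methoxy-4-(triisopropylsilyloxy)benzaldehyde | COc1cc(C=O)ccc1O[Si](C(C)C)(C(C)C)C(C)C | intermediate
10 | (Z)-O-dibutylboryl enolate of 7 (formed in the flask) | CCCCB(CCCC)O/C(=C\c1cc(CCCO[Si](C)(C)C(C)(C)C)ccc1F)N1[C@H](Cc2ccccc2)COC1=O | intermediate
11 | O-dibutylboryl aldolate of 12 (formed in the flask) | Fc1ccc(CCCO[Si](C)(C)C(C)(C)C)cc1[C@@H](C(=O)N1[C@H](Cc2ccccc2)COC1=O)[C@H](c1ccc(O[Si](C(C)C)(C(C)C)C(C)C)c(OC)c1)OB(CCCC)CCCC | intermediate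
12 | (R)-4-benzyl-3-[(2R,3R)-2-[5-(3-tert-butyldimethylsilyloxypropyl)-2-fluorophenyl]-3-hydroxy-3-(3-methoxy-4-triisopropylsilyloxyphenyl)propanoyl]oxazolidin-2-one | Fc1ccc(CCCO[Si](C)(C)C(C)(C)C)cc1[C@@H](C(=O)N1[C@H](Cc2ccccc2)COC1=O)[C@H](c1ccc(O[Si](C(C)C)(C(C)C)C(C)C)c(OC)c1)O | intermediate
13 | (1R,2S)-2-[5-(3-tert-butyldimethylsilyloxypropyl)-2-fluorophenyl]-1-(3-methoxy-4-triisopropylsilyloxyphenyl)propane-1,3-diol | Fc1ccc(CCCO[Si](C)(C)C(C)(C)C)cc1[C@@H](CO)[C@H](c1ccc(O[Si](C(C)C)(C(C)C)C(C)C)c(OC)c1)O | intermediate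
14 | (1R,2S)-2-[5-(3-tert-butyldimethylsilyloxypropyl)-2-fluorophenyl]-1-(3-methoxy-4-triisopropylsilyloxyphenyl)-3-(triisopropylsilyloxy)propan-1-ol | Fc1ccc(CCCO[Si](C)(C)C(C)(C)C)cc1[C@@H](CO[Si](C(C)C)(C(C)C)C(C)C)[C@H](c1ccc(O[Si](C(C)C)(C(C)C)C(C)C)c(OC)c1)O | intermediate
15 | lithium alkoxide of 14 lithiated ortho to fluorine (formed in the flask) | Fc1c([Li])cc(CCCO[Si](C)(C)C(C)(C)C)cc1[C@@H](CO[Si](C(C)C)(C(C)C)C(C)C)[C@H](c1ccc(O[Si](C(C)C)(C(C)C)C(C)C)c(OC)c1)O[Li] | intermediate
16 | C7–C7a aryne bearing the lithium alkoxide tether (formed in the flask) | C1#CC=C(CCCO[Si](C)(C)C(C)(C)C)C=C1[C@@H](CO[Si](C(C)C)(C(C)C)C(C)C)[C@H](c1ccc(O[Si](C(C)C)(C(C)C)C(C)C)c(OC)c1)O[Li] | intermediate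
17 | (2R,3S)-7-lithio-5-(3-tert-butyldimethylsilyloxypropyl)-2-(3-methoxy-4-triisopropylsilyloxyphenyl)-3-(triisopropylsilyloxymethyl)-2,3-dihydrobenzofuran (formed in the flask) | CC(C)(C)[Si](C)(C)OCCCc2cc([Li])c3c(c2)[C@@H](CO[Si](C(C)C)(C(C)C)C(C)C)[C@H](c2ccc(O[Si](C(C)C)(C(C)C)C(C)C)c(OC)c2)O3 | intermediate
18 | dimethyl [(2R,3S)-5-(3-tert-butyldimethylsilyloxypropyl)-2-(3-methoxy-4-triisopropylsilyloxyphenyl)-3-(triisopropylsilyloxymethyl)-2,3-dihydrobenzofuran-7-yl]boronate (formed in the flask) | CC(C)(C)[Si](C)(C)OCCCc2cc(B(OC)OC)c3c(c2)[C@@H](CO[Si](C(C)C)(C(C)C)C(C)C)[C@H](c2ccc(O[Si](C(C)C)(C(C)C)C(C)C)c(OC)c2)O3 | intermediate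
19 | (2R,3S)-5-(3-tert-butyldimethylsilyloxypropyl)-2-(3-methoxy-4-triisopropylsilyloxyphenyl)-3-(triisopropylsilyloxymethyl)-2,3-dihydrobenzofuran-7-ol | CC(C)(C)[Si](C)(C)OCCCc2cc(O)c3c(c2)[C@@H](CO[Si](C(C)C)(C(C)C)C(C)C)[C@H](c2ccc(O[Si](C(C)C)(C(C)C)C(C)C)c(OC)c2)O3 | intermediate
20 | (2R,3S)-5-(3-tert-butyldimethylsilyloxypropyl)-7-methoxy-2-(3-methoxy-4-triisopropylsilyloxyphenyl)-3-(triisopropylsilyloxymethyl)-2,3-dihydrobenzofuran | CC(C)(C)[Si](C)(C)OCCCc2cc(OC)c3c(c2)[C@@H](CO[Si](C(C)C)(C(C)C)C(C)C)[C@H](c2ccc(O[Si](C(C)C)(C(C)C)C(C)C)c(OC)c2)O3 | intermediate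
21 | 3-[(2R,3S)-7-methoxy-2-(3-methoxy-4-triisopropylsilyloxyphenyl)-3-(triisopropylsilyloxymethyl)-2,3-dihydrobenzofuran-5-yl]propan-1-ol | OCCCc2cc(OC)c3c(c2)[C@@H](CO[Si](C(C)C)(C(C)C)C(C)C)[C@H](c2ccc(O[Si](C(C)C)(C(C)C)C(C)C)c(OC)c2)O3 | intermediate
22 | ferulic acid, (E)-3-(4-hydroxy-3-methoxyphenyl)prop-2-enoic acid | COc1cc(/C=C/C(=O)O)ccc1O | starting material
23 | tert-butyldimethylsilyl (E)-3-[4-(tert-butyldimethylsilyloxy)-3-methoxyphenyl]prop-2-enoate (formed in the flask) | COc1cc(/C=C/C(=O)O[Si](C)(C)C(C)(C)C)ccc1O[Si](C)(C)C(C)(C)C | intermediate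
24 | (E)-3-[4-(tert-butyldimethylsilyloxy)-3-methoxyphenyl]prop-2-enoic acid | COc1cc(/C=C/C(=O)O)ccc1O[Si](C)(C)C(C)(C)C | intermediate
25 | 3-[(2R,3S)-7-methoxy-2-(3-methoxy-4-triisopropylsilyloxyphenyl)-3-(triisopropylsilyloxymethyl)-2,3-dihydrobenzofuran-5-yl]propyl (E)-3-[4-(tert-butyldimethylsilyloxy)-3-methoxyphenyl]prop-2-enoate | COc1cc(/C=C/C(=O)OCCCc2cc(OC)c3c(c2)[C@@H](CO[Si](C(C)C)(C(C)C)C(C)C)[C@H](c2ccc(O[Si](C(C)C)(C(C)C)C(C)C)c(OC)c2)O3)ccc1O[Si](C)(C)C(C)(C)C | intermediate
26 | 3-[(2R,3S)-2-(4-hydroxy-3-methoxyphenyl)-3-(hydroxymethyl)-7-methoxy-2,3-dihydrobenzofuran-5-yl]propyl (E)-3-(4-hydroxy-3-methoxyphenyl)prop-2-enoate | COc1cc(/C=C/C(=O)OCCCc2cc(OC)c3c(c2)[C@@H](CO)[C@H](c2ccc(O)c(OC)c2)O3)ccc1O | target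

**Step count**
Total steps: 12. Longest linear sequence: 10 steps (steps 1, 2, 4, 5, 6, 7, 8, 9, 11, 12).

**Steps most likely to fail**

Step 7. Several processes could divert the aryne cascade:
- metalation on ring B (between the methoxy group and the carbinol carbon) or at a benzylic C–H instead of ortho to fluorine;
- capture of the aryne by leftover s-BuLi or by a second aryllithium before the alkoxide closes;
- migration of the primary TIPS group to the alkoxide, which would let the other oxygen cyclise;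
- protonation of the C7 aryllithium before borylation.

Fallback: setting out from 14, the two C–O bonds would be made one after the other. Intramolecular nucleophilic aromatic substitution of fluoride by the potassium alkoxide (KHMDS or KOt-Bu, DMF, 60–80 °C), a closure known for 2-(2-fluoroaryl)ethanols, should give (2R,3S)-5-(3-tert-butyldimethylsilyloxypropyl)-2-(3-methoxy-4-triisopropylsilyloxyphenyl)-3-(triisopropylsilyloxymethyl)-2,3-dihydrobenzofuran F1. Ortho-lithiation of F1 at C7 directed by O1 (n-BuLi, TMEDA, Et2O, 0 °C), then B(OMe)3 and H2O2/AcOH, would return the route at 19.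

Step 4. The conjugated boron enolate may add sluggishly to the electron-rich aldehyde, the syn selectivity may erode, and the adduct may suffer retro-aldol cleavage or epimerisation at the acidic aryl-bearing carbon during work-up and in the reduction that follows.

Fallback: setting out from acid 4, coupling with (R)-4-benzylthiazolidine-2-thione (EDC·HCl, DMAP, CH2Cl2) would give (R)-4-benzyl-3-{2-[5-(3-tert-butyldimethylsilyloxypropyl)-2-fluorophenyl]acetyl}thiazolidine-2-thione F2. Its chlorotitanium enolate (TiCl4, i-Pr2NEt, N-methyl-2-pyrrolidinone, CH2Cl2, 0 °C), made with the two-equivalent base/ligand protocol that gives the same syn facial sense as the boron aldol, should add to 9 at −78 °C to give (R)-4-benzyl-3-[(2R,3R)-2-[5-(3-tert-butyldimethylsilyloxypropyl)-2-fluorophenyl]-3-hydroxy-3-(3-methoxy-4-triisopropylsilyloxyphenyl)propanoyl]thiazolidine-2-thione F3. The thione auxiliary is displaced by NaBH4 (THF/EtOH, 0 °C) under milder conditions than the oxazolidinone, and the route is rejoined at diol 13.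

Step 1. The alkylborane may undergo protodeboronation, the alkylpalladium intermediate may undergo β-hydride elimination to give the debrominated acid, transmetalation may be slow beside the carboxylate, and some TBS may be lost on acidification.

Fallback: setting out from 2, Sonogashira coupling with tert-butyldimethyl(prop-2-yn-1-yloxy)silane (PdCl2(PPh3)2, CuI, Et3N, DMF, 70 °C) should give 2-{5-[3-(tert-butyldimethylsilyloxy)prop-1-yn-1-yl]-2-fluorophenyl}acetic acid F4. Hydrogenation of the alkyne (H2, palladium on carbon, EtOAc, rt) would return the route at 4.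

**Further compounds**
F1 | step 7 | (2R,3S)-5-(3-tert-butyldimethylsilyloxypropyl)-2-(3-methoxy-4-triisopropylsilyloxyphenyl)-3-(triisopropylsilyloxymethyl)-2,3-dihydrobenzofuran | CC(C)(C)[Si](C)(C)OCCCc2ccc3c(c2)[C@@H](CO[Si](C(C)C)(C(C)C)C(C)C)[C@H](c2ccc(O[Si](C(C)C)(C(C)C)C(C)C)c(OC)c2)O3
F2 | step 4 | (R)-4-benzyl-3-{2-[5-(3-tert-butyldimethylsilyloxypropyl)-2-fluorophenyl]acetyl}thiazolidine-2-thione | O=C(Cc1cc(CCCO[Si](C)(C)C(C)(C)C)ccc1F)N1[C@H](Cc2ccccc2)CSC1=S
F3 | step 4 | (R)-4-benzyl-3-[(2R,3R)-2-[5-(3-tert-butyldimethylsilyloxypropyl)-2-fluorophenyl]-3-hydroxy-3-(3-methoxy-4-triisopropylsilyloxyphenyl)propanoyl]thiazolidine-2-thione | Fc1ccc(CCCO[Si](C)(C)C(C)(C)C)cc1[C@@H](C(=O)N1[C@H](Cc2ccccc2)CSC1=S)[C@H](c1ccc(O[Si](C(C)C)(C(C)C)C(C)C)c(OC)c1)O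
F4 | step 1 | 2-{5-[3-(tert-butyldimethylsilyloxy)prop-1-yn-1-yl]-2-fluorophenyl}acetic acid | OC(=O)Cc1cc(C#CCO[Si](C)(C)C(C)(C)C)ccc1F
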